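## The problem

Compound 26 is a depsidone: rings A and B are joined twice, by a diaryl ether oxygen and by an aryl ester, so that a seven-membered dioxepinone lies between two benzene rings, and ring B also carries a fused five-membered 3-hydroxyphthalide. Both carbons of the ether bridge have two ortho substituents, so coupling two finished arenes at this oxygen would be slow. The only stereocentre is the (R)-configured lactol carbon; nothing else in the molecule can control it, so its configuration has to come from an external auxiliary. A free 3-hydroxyphthalide can open to the aldehyde acid, so the centre must stay masked as a mixed acetal until the last, neutral step. That acetal (a pseudoester) is opened by hydroxide or alkoxide, exchanges under acid, and can open and re-close when the oxygen ortho to it is a free phenol. The depsidone ester is cleaved by nucleophiles, and the electron-rich phenols of both rings are best kept protected to the end. The feature that allows the key step lies in ring A: the carbons bearing OCH3, OH and the ether oxygen are contiguous and are followed by the ester-bearing carbon, C–CH3 and C–H. Four of these (C–OH, C–OCH3, C–H, C–CH3) are C3 to C6 of a 3,4-dioxygenated 6-methyl-2-pyrone, and the other two (C–OAr and C–CO2R) are an alkyne that carries the ring B oxygen and an ester.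

## Retrosynthesis

**26 from 25.** The two aryl benzyl ethers and the O–CH(CH3)Ph bond of the acetal are cut. Hydrogenolysis is the one unmasking that is neutral and does not touch the bonds between the lactol carbon and its oxygens. The (S)-1-phenylethyl group in 25 is both the protecting group of the lactol and the handle that makes the two configurations of the acetal carbon separable.

**25 from 24, 23 and 22.** The ester C–O bond of the seven-membered ring is cut, giving hydroxy acid 24. Closing the ester last is preferred to closing the ether last, because carbodiimide lactonisation of such hydroxy acids is the established depsidone ring closure, and an intramolecular Ullmann reaction would again meet the hindered ether. Acid 24 comes from the 2-(trimethylsilyl)ethyl ester 23, and the phenol of 23 from the 4-methoxybenzyl (PMB) ether 22. A silyl ether on this oxygen was rejected: in an earlier ring B intermediate (16) it would sit next to a free phenol and would migrate to it under base. An alkyl-type group that is removed oxidatively under neutral conditions does not migrate.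

**22 from 20 and 4 (key disconnection).** The two C–C bonds of ring A that flank the ether-bearing and the ester-bearing carbons are cut. This leaves pyrone 4 and the aryl ynol ether ester 20, and carbon dioxide is lost in the forward direction. Against the neighbouring cut at the ether C–O bond, this one makes the hindered ether oxygen enter as a simple phenol oxygen, and ring A shrinks to a seven-carbon pyrone. The forward reaction must be regioselective (pyrone C3 to the oxygen-bearing alkyne carbon) and must tolerate heating.

**20 from 19, 17, 16 and 6.** The triple bond is traced to the (Z)-2-bromoacrylate 19 by anti-elimination of hydrogen bromide. Compound 19 comes from the (E)-3-aryloxyacrylate 17 by bromination and dehydrobromination, and 17 from phenol 16 and propiolate 6 by conjugate addition. All three are standard operations. The strongly basic metalation route to ynol ethers is ruled out by the lactone. The acetal epimers are separated at 17, the first compound in which the ortho phenol is capped and the acetal can no longer open and re-close; only the (3R)-epimer 17 is carried on.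

**16 from 14 and 15; 14 from 13 and 12.** The acetal C–O bond is cut to the pseudo-acid 14 and (S)-1-phenylethanol 15. Compound 14 is the hydrolysis product of formyl ester 13, whose aldehyde carbon is attached ortho to the phenol of 12. Building the lactol carbon by formylation is preferred to oxidising a ring methyl group of a 3,6-dimethylbenzoate. That oxidation would need radical bromination, which attacks benzyl and PMB ethers and cannot tell two aryl methyl groups apart.

**12 from 10, 9, 8 and 7.** The phenol oxygen of 12 comes from the bromide 10 by borylation and oxidation. The bromine is placed first, on methyl 2,4-dihydroxy-3-methylbenzoate 7, where only one ring position is activated. The two hydroxyl groups are then protected in the order of their reactivity (free 4-OH as the PMB ether 9, hydrogen-bonded 2-OH as the benzyl ether 10). The three oxygens of ring B are therefore different from the start.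

**4 from 3, 2 and 1; 6 from 5.** The benzyloxy group at pyrone C3 is traced to a carbenoid O–H insertion of diazo compound 2, giving 3, which is then O-methylated. Compound 2 comes from 4-hydroxy-6-methyl-2-pyrone 1 by diazo transfer. This avoids alkoxide displacement on a pyrone that also has electrophilic C4 and C6. Ester 6 is made from propiolic acid 5.

## Roads not taken

**Alternative 1:** The diaryl ether C–O bond is cut and the ester kept, so the precursor is the depside A1. The forward key step is a cytochrome P450 phenol coupling that joins the ring A hydroxyl ortho to the ester to the only unsubstituted ring B carbon and gives depsidone A2. Its merits are real: A1 needs only an esterification of two simple aromatic units, no protecting groups are required in principle, and the hindered ether is made without any coupling reagent. In step count this road is clearly better than the chosen one. Its weak points are two. The enzyme has to accept this exact substitution pattern, which cannot be predicted from structure. And A2 lacks the lactol hydroxyl, so a benzylic hydroxylation of the phthalide CH2 must follow on a polyphenolic depsidone, with no means to control or keep the configuration. The chosen plan sets against the shorter route that its oxidation levels are fixed from the start, that it uses bench reagents only, and that it has a defined handle for the (R) centre.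

**Alternative 2:** Two C–C bonds of ring B are cut, leading to the ring A aryloxy enone A3 and a malonate diester. The forward key step is a Michael addition followed by a Claisen condensation, giving cyclohexanedione A4, which is aromatised later. The merit is that the ether oxygen again enters unhindered, as an α-aryloxy ketone, and that the anion chemistry is robust. The weak points are that A4 has to be dehydrogenated to a resorcinol, that the two new phenols must then be differentiated for the lactonisation, and that the acetal and the tert-butyl ester have to be opened with acid. The lactol then forms last with no control of configuration. In avoiding the hindered ether this road is as good as the chosen one. The chosen plan sets against it that ring B is aromatic and differentiated throughout and that the lactol carbon is carried as a resolvable acetal.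

**Alternative 3:** The acyl–O and O–CH bonds of the phthalide are cut, leading to the depsidone-fused 2-benzyloxybenzocyclobutenone A5. The forward key step is a Baeyer–Villiger oxidation in which the benzyloxy-bearing carbon migrates with retention and gives the protected target A6. Its merit is that the stereocentre is made by a stereospecific migration, without discarding an epimer. In this respect it is better than the chosen plan, which sets its centre by a separation and loses the other epimer. Its weak points are that an enantiopure four-membered ketone fused to a fully substituted ring B has no obvious preparation, that a peracid meets several electron-rich arenes, and that the diaryl ether of the depsidone still has to be made in some other way. The chosen plan sets against it a cheap auxiliary, ordinary acetal chemistry, and a key step that solves the ether problem.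

Key step: step 15

Assumption: the lactol carbon of 26, like that of other 3-hydroxyphthalides, is taken to keep its configuration only in neutral, aprotic media; the last step and the isolation are therefore run without acid or base.

## Route

Step 1
Reactants: 1 4-hydroxy-6-methyl-2H-pyran-2-one
Product: 2 3-diazo-6-methyl-2H-pyran-2,4(3H)-dione
Conditions: 4-acetamidobenzenesulfonyl azide, Et3N, MeCN, 0 °C to rt
Reagents that add atoms: 4-acetamidobenzenesulfonyl azide, CC(=O)Nc1ccc(cc1)S(=O)(=O)N=[N+]=[N-]
Why: Regitz diazo transfer to a cyclic 1,3-dicarbonyl compound (the 2,4-dione tautomer of 1); C3 is the only doubly activated carbon.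

Step 2
Reactants: 2 3-diazo-6-methyl-2H-pyran-2,4(3H)-dione
Product: 3 3-(benzyloxy)-4-hydroxy-6-methyl-2H-pyran-2-one
Conditions: BnOH (5 equiv), Rh2(OAc)4 (1 mol%), 1,2-dichloroethane, 80 °C
Reagents that add atoms: benzyl alcohol, OCc1ccccc1
Why: Rhodium-carbenoid O–H insertion of a cyclic 2-diazo-1,3-dicarbonyl compound into an alcohol; the insertion product enolises to the hydroxypyrone, so the benzyloxy group arrives at C3 without alkoxide displacement on the pyrone.

Step 3
Reactants: 3 3-(benzyloxy)-4-hydroxy-6-methyl-2H-pyran-2-one
Product: 4 3-(benzyloxy)-4-methoxy-6-methyl-2H-pyran-2-one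
Conditions: Me2SO4, K2CO3, acetone, reflux
Reagents that add atoms: dimethyl sulfate, COS(=O)(=O)OC
Why: O-methylation of the vinylogous acid under the usual conditions for 4-methoxy-2-pyrones; the 2-methoxy-4-pyranone isomer is the expected minor, separable product.

Step 4
Reactants: 5 propiolic acid
Product: 6 2-(trimethylsilyl)ethyl propiolate
Conditions: 2-(trimethylsilyl)ethanol, DCC, DMAP (5 mol%), CH2Cl2, −20 to 0 °C
Reagents that add atoms: 2-(trimethylsilyl)ethanol, C[Si](C)(C)CCO
Why: Steglich esterification; low temperature and little DMAP keep the amine from adding to the propiolate.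

Step 5
Reactants: 7 methyl 2,4-dihydroxy-3-methylbenzoate
Product: 8 methyl 5-bromo-2,4-dihydroxy-3-methylbenzoate
Conditions: NBS (1.0 equiv), MeCN, 0 °C
Reagents that add atoms: N-bromosuccinimide, O=C1CCC(=O)N1Br
Why: Electrophilic aromatic bromination; C5 is ortho to the 4-hydroxyl and para to the 2-hydroxyl, whereas C6 is meta to both.

Step 6
Reactants: 8 methyl 5-bromo-2,4-dihydroxy-3-methylbenzoate
Product: 9 methyl 5-bromo-2-hydroxy-4-[(4-methoxybenzyl)oxy]-3-methylbenzoate
Conditions: PMBCl (1.05 equiv), K2CO3 (1.1 equiv), DMF, rt
Reagents that add atoms: 4-methoxybenzyl chloride, COc1ccc(CCl)cc1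
Why: Williamson etherification; the 2-hydroxyl is tied up in a hydrogen bond to the ester, so the 4-hydroxyl is alkylated selectively, as is usual for 2,4-dihydroxybenzoates.

Step 7
Reactants: 9 methyl 5-bromo-2-hydroxy-4-[(4-methoxybenzyl)oxy]-3-methylbenzoate
Product: 10 methyl 2-(benzyloxy)-5-bromo-4-[(4-methoxybenzyl)oxy]-3-methylbenzoate
Conditions: BnBr, K2CO3, DMF, 60 °C
Reagents that add atoms: benzyl bromide, BrCc1ccccc1
Why: Williamson etherification of the hydrogen-bonded phenol under more forcing conditions.

Step 8
Reactants: 10 methyl 2-(benzyloxy)-5-bromo-4-[(4-methoxybenzyl)oxy]-3-methylbenzoate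
Product: 12 methyl 2-(benzyloxy)-5-hydroxy-4-[(4-methoxybenzyl)oxy]-3-methylbenzoate, via pinacol boronate 11 (not isolated)
Conditions: B2pin2, Pd(dppf)Cl2 (3 mol%), KOAc, 1,4-dioxane, 90 °C; then 30% H2O2, 1 M NaOH, THF, 0 °C
Reagents that add atoms: bis(pinacolato)diboron, CC1(C)OB(OC1(C)C)B1OC(C)(C)C(C)(C)O1 (boron of 11); hydrogen peroxide, OO (oxygen of 12)
Why: Miyaura borylation of an aryl bromide with one ortho substituent, followed by oxidation of the aryl boronate; the result is the single free phenol of ring B, already distinct from the PMB- and benzyl-protected oxygens.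

Step 9
Reactants: 12 methyl 2-(benzyloxy)-5-hydroxy-4-[(4-methoxybenzyl)oxy]-3-methylbenzoate
Product: 13 methyl 2-(benzyloxy)-6-formyl-5-hydroxy-4-[(4-methoxybenzyl)oxy]-3-methylbenzoate
Conditions: MgCl2 (2 equiv), Et3N (4 equiv), (CH2O)n, MeCN, reflux
Reagents that add atoms: paraformaldehyde (formaldehyde), C=O
Why: Ortho-formylation of a phenol with MgCl2, Et3N and paraformaldehyde (Casnati–Skattebøl reaction); the ArOMgCl species delivers formaldehyde only ortho to oxygen, and C6 is the only free ring carbon.

Step 10
Reactants: 13 methyl 2-(benzyloxy)-6-formyl-5-hydroxy-4-[(4-methoxybenzyl)oxy]-3-methylbenzoate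
Product: 14 2-(benzyloxy)-6-formyl-5-hydroxy-4-[(4-methoxybenzyl)oxy]-3-methylbenzoic acid (ring tautomer: 7-(benzyloxy)-3,4-dihydroxy-5-[(4-methoxybenzyl)oxy]-6-methylisobenzofuran-1(3H)-one)
Conditions: LiOH, THF/MeOH/H2O, 40 °C; then 1 M HCl, 0 °C
Reagents that add atoms: lithium hydroxide, [Li+].[OH-]
Why: Saponification of a 2-formylbenzoate, which is helped by the neighbouring aldehyde; 14 is a ring–chain tautomeric pair and is used as such.

Step 11
Reactants: 14 2-(benzyloxy)-6-formyl-5-hydroxy-4-[(4-methoxybenzyl)oxy]-3-methylbenzoic acid; 15 (S)-1-phenylethanol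
Product: 16 7-(benzyloxy)-4-hydroxy-5-[(4-methoxybenzyl)oxy]-6-methyl-3-[(S)-1-phenylethoxy]isobenzofuran-1(3H)-one (both epimers at C3)
Conditions: 15 (3 equiv), PPTS (10 mol%), toluene, 4 Å MS, 80 °C
Reagents that add atoms: none
Why: Pseudoester formation: a 2-formylbenzoic acid with two ortho substituents reacts with alcohols at the lactol carbon of its ring tautomer and not at the carboxyl group. The C–O bond of 15 is not broken, so its (S) configuration is kept; C3 forms as both epimers and no control is expected here.

Step 12
Reactants: 16 7-(benzyloxy)-4-hydroxy-5-[(4-methoxybenzyl)oxy]-6-methyl-3-[(S)-1-phenylethoxy]isobenzofuran-1(3H)-one (both epimers at C3); 6 2-(trimethylsilyl)ethyl propiolate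
Product: 17 2-(trimethylsilyl)ethyl (E)-3-({(3R)-7-(benzyloxy)-5-[(4-methoxybenzyl)oxy]-6-methyl-1-oxo-3-[(S)-1-phenylethoxy]-1,3-dihydroisobenzofuran-4-yl}oxy)acrylate
Conditions: 6 (1.2 equiv), DABCO (20 mol%), CH2Cl2, 0 °C to rt; chromatography on silica
Reagents that add atoms: none
Why: Amine-catalysed conjugate addition of a phenol to a propiolate, which gives the (E)-3-aryloxyacrylate from both epimers of 16. Capping the phenol removes the ortho hydroxyl through which the acetal could open and re-close, so the (3R)-epimer 17 can be separated here from the co-formed (3S)-epimer, which is discarded. The two are diastereomers because of the (S)-1-phenylethyl group, so the stereocentre is set by this separation and its configuration must be assigned at this point.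

Step 13
Reactants: 17 2-(trimethylsilyl)ethyl (E)-3-({(3R)-7-(benzyloxy)-5-[(4-methoxybenzyl)oxy]-6-methyl-1-oxo-3-[(S)-1-phenylethoxy]-1,3-dihydroisobenzofuran-4-yl}oxy)acrylate
Product: 19 2-(trimethylsilyl)ethyl (Z)-2-bromo-3-({(3R)-7-(benzyloxy)-5-[(4-methoxybenzyl)oxy]-6-methyl-1-oxo-3-[(S)-1-phenylethoxy]-1,3-dihydroisobenzofuran-4-yl}oxy)acrylate, via dibromide 18 (not isolated)
Conditions: Br2 (1.0 equiv), CH2Cl2, −78 °C; then Et3N (3 equiv), −78 °C to rt
Reagents that add atoms: bromine, BrBr
Why: Bromine addition to the enol ether double bond and E1cB loss of HBr through the α-hydrogen, the standard route to 2-bromo-3-alkoxyacrylates. The (Z) isomer, with bromine and aryloxy cis, is expected and places H and Br anti for step 14.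

Step 14
Reactants: 19 2-(trimethylsilyl)ethyl (Z)-2-bromo-3-({(3R)-7-(benzyloxy)-5-[(4-methoxybenzyl)oxy]-6-methyl-1-oxo-3-[(S)-1-phenylethoxy]-1,3-dihydroisobenzofuran-4-yl}oxy)acrylate
Product: 20 2-(trimethylsilyl)ethyl 3-({(3R)-7-(benzyloxy)-5-[(4-methoxybenzyl)oxy]-6-methyl-1-oxo-3-[(S)-1-phenylethoxy]-1,3-dihydroisobenzofuran-4-yl}oxy)propiolate
Conditions: NaHMDS (1.1 equiv), THF, −78 °C
Reagents that add atoms: none
Why: Anti-dehydrobromination of a (Z)-2-bromovinyl ether with a hindered amide base, the reaction type used to make alkynyl ethers and alkynes from vinyl bromides. At −78 °C the silazide should be too weak to remove the acetal C–H and too hindered to add to the product.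

Step 15
Reactants: 20 2-(trimethylsilyl)ethyl 3-({(3R)-7-(benzyloxy)-5-[(4-methoxybenzyl)oxy]-6-methyl-1-oxo-3-[(S)-1-phenylethoxy]-1,3-dihydroisobenzofuran-4-yl}oxy)propiolate; 4 3-(benzyloxy)-4-methoxy-6-methyl-2H-pyran-2-one
Product: 22 2-(trimethylsilyl)ethyl 3-(benzyloxy)-2-({(3R)-7-(benzyloxy)-5-[(4-methoxybenzyl)oxy]-6-methyl-1-oxo-3-[(S)-1-phenylethoxy]-1,3-dihydroisobenzofuran-4-yl}oxy)-4-methoxy-6-methylbenzoate, via bridged lactone adduct 21 (not isolated)
Conditions: 4 (2 equiv), BHT (cat.), toluene, 160 °C, sealed tube
Reagents that add atoms: none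
Why: Proposed new method: thermal [4+2] addition of the pyrone diene (C3 to C6) of 4 to the alkyne of 20 gives the bridged lactone 21, which loses CO2 by retro-[4+2] and delivers ring A already aromatic; the closest known reaction type is the Diels–Alder and retro-Diels–Alder benzannulation of alkoxy-2-pyrones with alkynoates, and an aryloxy-substituted propiolate has not been used as the dienophile. Ring A is closed by an intermolecular cycloaddition that forms the C3–C(OAr) and C6–C(CO2R) bonds in one event, followed by cycloreversion. No stereocentre is created in 22, since the bridgeheads of 21 vanish on aromatisation, and the acetal centre is a spectator in a neutral, aprotic medium. The step needs regioselectivity. Pyrone C3, the α-carbon of the vinylogous ester set up by the 4-methoxy group, is the nucleophilic diene terminus and C6 the electrophilic one; they match the push–pull alkyne, whose oxygen-bearing carbon is electrophilic and whose ester-bearing carbon is nucleophilic. The aryl ynol ether has no hydrogen β to oxygen, so the retro-ene fragmentation that limits alkyl ynol ethers at this temperature cannot occur.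

Step 16
Reactants: 22 2-(trimethylsilyl)ethyl 3-(benzyloxy)-2-({(3R)-7-(benzyloxy)-5-[(4-methoxybenzyl)oxy]-6-methyl-1-oxo-3-[(S)-1-phenylethoxy]-1,3-dihydroisobenzofuran-4-yl}oxy)-4-methoxy-6-methylbenzoate
Product: 23 2-(trimethylsilyl)ethyl 3-(benzyloxy)-2-({(3R)-7-(benzyloxy)-5-hydroxy-6-methyl-1-oxo-3-[(S)-1-phenylethoxy]-1,3-dihydroisobenzofuran-4-yl}oxy)-4-methoxy-6-methylbenzoate
Conditions: DDQ (1.3 equiv), CH2Cl2/pH 7 phosphate buffer, 0 °C to rt
Reagents that add atoms: none
Why: Oxidative cleavage of a PMB ether; the benzyl ethers and the 1-phenylethyl acetal lack the para-methoxy group and are not oxidised, and the neutral medium leaves the acetal centre alone.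

Step 17
Reactants: 23 2-(trimethylsilyl)ethyl 3-(benzyloxy)-2-({(3R)-7-(benzyloxy)-5-hydroxy-6-methyl-1-oxo-3-[(S)-1-phenylethoxy]-1,3-dihydroisobenzofuran-4-yl}oxy)-4-methoxy-6-methylbenzoate
Product: 24 3-(benzyloxy)-2-({(3R)-7-(benzyloxy)-5-hydroxy-6-methyl-1-oxo-3-[(S)-1-phenylethoxy]-1,3-dihydroisobenzofuran-4-yl}oxy)-4-methoxy-6-methylbenzoic acid
Conditions: TBAF (3 equiv), THF, 0 °C to rt; aq NH4Cl
Reagents that add atoms: none
Why: Fluoride-induced fragmentation of a 2-(trimethylsilyl)ethyl ester; the attack is at silicon, so the double ortho substitution that would block saponification of this benzoate does not matter.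

Step 18
Reactants: 24 3-(benzyloxy)-2-({(3R)-7-(benzyloxy)-5-hydroxy-6-methyl-1-oxo-3-[(S)-1-phenylethoxy]-1,3-dihydroisobenzofuran-4-yl}oxy)-4-methoxy-6-methylbenzoic acid
Product: 25 di-O-benzyl depsidone acetal (the seven-membered lactone of 24; one benzyloxy group on ring A and one on ring B; the (3R)-3-[(S)-1-phenylethoxy]phthalide fused to ring B)
Conditions: EDC·HCl (1.5 equiv), DMAP (0.2 equiv), CH2Cl2, 0 °C to rt
Reagents that add atoms: none
Why: Carbodiimide lactonisation of a 2-(2-hydroxyaryloxy)benzoic acid, the classical depsidone ring closure; the only free phenol is the one that closes the seven-membered ring.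

Step 19
Reactants: 25 di-O-benzyl depsidone acetal
Product: 26 target depsidone (ring A in order from the ester carbon: C–CH3; C–H; C–OCH3; C–OH; C–O of the ether. Ring B in order from the ether carbon: C–O of the ester; C–CH3; C–OH; C–C(=O) of the phthalide; C–CH(OH) lactol carbon of (R) configuration)
Conditions: H2 (1 atm), Pd/C, EtOAc, rt
Reagents that add atoms: none
Why: Hydrogenolysis of two aryl benzyl ethers and of the O–CH(CH3)Ph bond of the acetal. The bonds from the lactol carbon to its two oxygens are not broken, so the (R) configuration fixed in step 12 should be retained, and the medium is neutral and aprotic.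

## Compound list

1 | 4-hydroxy-6-methyl-2H-pyran-2-one | Cc1cc(O)cc(=O)o1 | starting material
2 | 3-diazo-6-methyl-2H-pyran-2,4(3H)-dione | CC1=CC(=O)C(=[N+]=[N-])C(=O)O1 | intermediate
3 | 3-(benzyloxy)-4-hydroxy-6-methyl-2H-pyran-2-one | Cc1cc(O)c(OCc2ccccc2)c(=O)o1 | intermediate
4 | 3-(benzyloxy)-4-methoxy-6-methyl-2H-pyran-2-one | COc1cc(C)oc(=O)c1OCc1ccccc1 | intermediate
5 | propiolic acid | C#CC(=O)O | starting material
6 | 2-(trimethylsilyl)ethyl propiolate | C#CC(=O)OCC[Si](C)(C)C | intermediate
7 | methyl 2,4-dihydroxy-3-methylbenzoate | COC(=O)c1ccc(O)c(C)c1O | starting material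
8 | methyl 5-bromo-2,4-dihydroxy-3-methylbenzoate | COC(=O)c1cc(Br)c(O)c(C)c1O | intermediate
9 | methyl 5-bromo-2-hydroxy-4-[(4-methoxybenzyl)oxy]-3-methylbenzoate | COC(=O)c1cc(Br)c(OCc2ccc(OC)cc2)c(C)c1O | intermediate
10 | methyl 2-(benzyloxy)-5-bromo-4-[(4-methoxybenzyl)oxy]-3-methylbenzoate | COC(=O)c1cc(Br)c(OCc2ccc(OC)cc2)c(C)c1OCc1ccccc1 | intermediate
11 | methyl 2-(benzyloxy)-4-[(4-methoxybenzyl)oxy]-3-methyl-5-(4,4,5,5-tetramethyl-1,3,2-dioxaborolan-2-yl)benzoate | COC(=O)c1cc(B2OC(C)(C)C(C)(C)O2)c(OCc2ccc(OC)cc2)c(C)c1OCc1ccccc1 | intermediate (not isolated)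
12 | methyl 2-(benzyloxy)-5-hydroxy-4-[(4-methoxybenzyl)oxy]-3-methylbenzoate | COC(=O)c1cc(O)c(OCc2ccc(OC)cc2)c(C)c1OCc1ccccc1 | intermediate
13 | methyl 2-(benzyloxy)-6-formyl-5-hydroxy-4-[(4-methoxybenzyl)oxy]-3-methylbenzoate | COC(=O)c1c(OCc2ccccc2)c(C)c(OCc2ccc(OC)cc2)c(O)c1C=O | intermediate
14 | 2-(benzyloxy)-6-formyl-5-hydroxy-4-[(4-methoxybenzyl)oxy]-3-methylbenzoic acid (ring tautomer: the 3-hydroxyphthalide) | OC(=O)c1c(OCc2ccccc2)c(C)c(OCc2ccc(OC)cc2)c(O)c1C=O | intermediate
15 | (S)-1-phenylethanol | C[C@H](O)c1ccccc1 | starting material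
16 | 7-(benzyloxy)-4-hydroxy-5-[(4-methoxybenzyl)oxy]-6-methyl-3-[(S)-1-phenylethoxy]isobenzofuran-1(3H)-one, both C3 epimers | Oc1c(OCc2ccc(OC)cc2)c(C)c(OCc2ccccc2)c2c1C(O[C@@H](C)c1ccccc1)OC2=O | intermediate
17 | 2-(trimethylsilyl)ethyl (E)-3-({(3R)-7-(benzyloxy)-5-[(4-methoxybenzyl)oxy]-6-methyl-1-oxo-3-[(S)-1-phenylethoxy]-1,3-dihydroisobenzofuran-4-yl}oxy)acrylate | C[Si](C)(C)CCOC(=O)/C=C/Oc1c(OCc2ccc(OC)cc2)c(C)c(OCc2ccccc2)c2c1[C@H](O[C@@H](C)c1ccccc1)OC2=O | intermediate
18 | 2-(trimethylsilyl)ethyl 2,3-dibromo-3-(aryloxy)propanoate from 17 (diastereomers at the two CHBr carbons) | C[Si](C)(C)CCOC(=O)C(Br)C(Br)Oc1c(OCc2ccc(OC)cc2)c(C)c(OCc2ccccc2)c2c1[C@H](O[C@@H](C)c1ccccc1)OC2=O | intermediate (not isolated)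
19 | 2-(trimethylsilyl)ethyl (Z)-2-bromo-3-({(3R)-7-(benzyloxy)-5-[(4-methoxybenzyl)oxy]-6-methyl-1-oxo-3-[(S)-1-phenylethoxy]-1,3-dihydroisobenzofuran-4-yl}oxy)acrylate | C[Si](C)(C)CCOC(=O)/C(Br)=C/Oc1c(OCc2ccc(OC)cc2)c(C)c(OCc2ccccc2)c2c1[C@H](O[C@@H](C)c1ccccc1)OC2=O | intermediate
20 | 2-(trimethylsilyl)ethyl 3-({(3R)-7-(benzyloxy)-5-[(4-methoxybenzyl)oxy]-6-methyl-1-oxo-3-[(S)-1-phenylethoxy]-1,3-dihydroisobenzofuran-4-yl}oxy)propiolate | C[Si](C)(C)CCOC(=O)C#COc1c(OCc2ccc(OC)cc2)c(C)c(OCc2ccccc2)c2c1[C@H](O[C@@H](C)c1ccccc1)OC2=O | intermediate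
21 | bridged lactone adduct (2-oxabicyclo[2.2.2]octa-5,7-dien-3-one; bridgeheads carry CH3 and OBn) of 4 and 20 | O=C1OC2(C)C=C(OC)C1(OCc1ccccc1)C(Oc1c(OCc3ccc(OC)cc3)c(C)c(OCc3ccccc3)c3c1[C@H](O[C@@H](C)c1ccccc1)OC3=O)=C2C(=O)OCC[Si](C)(C)C | intermediate (not isolated)
22 | 2-(trimethylsilyl)ethyl 3-(benzyloxy)-2-({(3R)-7-(benzyloxy)-5-[(4-methoxybenzyl)oxy]-6-methyl-1-oxo-3-[(S)-1-phenylethoxy]-1,3-dihydroisobenzofuran-4-yl}oxy)-4-methoxy-6-methylbenzoate | C[Si](C)(C)CCOC(=O)c1c(C)cc(OC)c(OCc2ccccc2)c1Oc1c(OCc2ccc(OC)cc2)c(C)c(OCc2ccccc2)c2c1[C@H](O[C@@H](C)c1ccccc1)OC2=O | intermediate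
23 | 2-(trimethylsilyl)ethyl 3-(benzyloxy)-2-({(3R)-7-(benzyloxy)-5-hydroxy-6-methyl-1-oxo-3-[(S)-1-phenylethoxy]-1,3-dihydroisobenzofuran-4-yl}oxy)-4-methoxy-6-methylbenzoate | C[Si](C)(C)CCOC(=O)c1c(C)cc(OC)c(OCc2ccccc2)c1Oc1c(O)c(C)c(OCc2ccccc2)c2c1[C@H](O[C@@H](C)c1ccccc1)OC2=O | intermediate
24 | 3-(benzyloxy)-2-({(3R)-7-(benzyloxy)-5-hydroxy-6-methyl-1-oxo-3-[(S)-1-phenylethoxy]-1,3-dihydroisobenzofuran-4-yl}oxy)-4-methoxy-6-methylbenzoic acid | OC(=O)c1c(C)cc(OC)c(OCc2ccccc2)c1Oc1c(O)c(C)c(OCc2ccccc2)c2c1[C@H](O[C@@H](C)c1ccccc1)OC2=O | intermediate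
25 | di-O-benzyl depsidone with the (3R)-3-[(S)-1-phenylethoxy]phthalide | COc1cc(C)c2c(c1OCc1ccccc1)Oc1c(c(C)c(OCc3ccccc3)c3c1[C@H](O[C@@H](C)c1ccccc1)OC3=O)OC2=O | intermediate
26 | target depsidone with the (R)-lactol (CNP0211607.1) | COc1cc(C)c2c(c1O)Oc1c(c(C)c(O)c3c1[C@H](O)OC3=O)OC2=O | target

## Step count and risks

Total: 19 steps. Longest linear sequence: 15 steps (7 to 26, steps 5 to 19).

**Step 15 (key step, proposed new method).** The cycloaddition may be too slow below the temperature at which the ynol ether ester decomposes, because a push–pull alkyne is a weaker dienophile than a plain alkynoate. It may also take the reverse orientation, because the 3-benzyloxy group, a donor on a diene terminus, works against the orientation set by the 4-methoxy group. The fallback uses known reaction classes and sets out from 4, 6 and 16. Propiolate 6 is brominated at the alkyne terminus (NBS, AgNO3 cat., acetone) to 2-(trimethylsilyl)ethyl 3-bromopropiolate F1. Heating F1 with pyrone 4 in toluene, as in the known pyrone–alkynoate benzannulation, gives through the bridged lactone F2 and loss of CO2 the ring A bromide 2-(trimethylsilyl)ethyl 3-(benzyloxy)-2-bromo-4-methoxy-6-methylbenzoate F3. A copper-mediated Ullmann ether coupling of F3 with phenol 16 (CuI, N,N-dimethylglycine, Cs2CO3, 1,4-dioxane, 100 °C) then gives 22 together with its (3S)-epimer F4, which is removed by chromatography. The route is rejoined at 22. This coupling of two doubly ortho-substituted partners is expected to be inefficient, which is why it is only the reserve.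

**Step 14.** The silazide may add to the electrophilic oxygen-bearing carbon of the ynol ether ester as it forms, or remove the acetal C–H of the phthalide and so erode the configuration fixed in step 12. The fallback sets out from 16 and F1 (made from 6 as above). The phenoxide of 16 (generated with NaH, THF, −78 °C) is treated with F1; conjugate addition at the bromine-bearing carbon and loss of bromide from the vinyl anion give 20 together with its (3S)-epimer F5. The pair is separated, or carried through step 15 and separated as 22 and F4. The route is rejoined at 20.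

**Step 9.** Formylation may stall, because the only free ortho position is flanked by the ester group, which also lowers the nucleophilicity of that carbon. The fallback sets out from 12. Bromination ortho to the phenol (NBS, MeCN, 0 °C) gives methyl 2-(benzyloxy)-6-bromo-5-hydroxy-4-[(4-methoxybenzyl)oxy]-3-methylbenzoate F6. Deprotonation with MeMgCl, bromine–magnesium exchange with iPrMgCl·LiCl (THF, −20 °C; the ortho ester assists and survives) and quenching with DMF give 13, where the route is rejoined.

**Step 19.** Hydrogenolysis may go on at the lactol carbon (over-reduction to the phthalide), and the freed lactol may equilibrate through the aldehyde acid with loss of configuration if traces of acid or base are present. The fallback sets out from 25 and replaces hydrogenolysis by Lewis-acid dealkylation (BCl3, pentamethylbenzene, CH2Cl2, −78 °C, cold quench). This cleaves the two benzyl ethers and the 1-phenylethyl group at its own benzylic carbon and gives 26 directly. No new compound lies on this path. The acidic reagent is itself a risk for the configuration, so this is a reserve only.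

**Step 2.** The carbenoid may be diverted into ring contraction (Wolff rearrangement) or into attack on the aromatic ring of benzyl alcohol instead of O–H insertion. The fallback sets out from 1. O-methylation (Me2SO4, K2CO3, acetone) gives 4-methoxy-6-methyl-2H-pyran-2-one F7, and bromination at C3 (NBS, CH2Cl2) gives 3-bromo-4-methoxy-6-methyl-2H-pyran-2-one F8. Copper-catalysed coupling with benzyl alcohol (CuI, 3,4,7,8-tetramethyl-1,10-phenanthroline, Cs2CO3, toluene, 100 °C) then gives 4, where the route is rejoined.

## Further compounds

F1 | step 15 | 2-(trimethylsilyl)ethyl 3-bromopropiolate | BrC#CC(=O)OCC[Si](C)(C)C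
F2 | step 15 | bridged lactone adduct of 4 and F1 (not isolated) | O=C1OC2(C)C=C(OC)C1(OCc1ccccc1)C(Br)=C2C(=O)OCC[Si](C)(C)C
F3 | step 15 | 2-(trimethylsilyl)ethyl 3-(benzyloxy)-2-bromo-4-methoxy-6-methylbenzoate | C[Si](C)(C)CCOC(=O)c1c(C)cc(OC)c(OCc2ccccc2)c1Br
F4 | step 15 | (3S)-epimer of 22 | C[Si](C)(C)CCOC(=O)c1c(C)cc(OC)c(OCc2ccccc2)c1Oc1c(OCc2ccc(OC)cc2)c(C)c(OCc2ccccc2)c2c1[C@@H](O[C@@H](C)c1ccccc1)OC2=O
F5 | step 14 | (3S)-epimer of 20 | C[Si](C)(C)CCOC(=O)C#COc1c(OCc2ccc(OC)cc2)c(C)c(OCc2ccccc2)c2c1[C@@H](O[C@@H](C)c1ccccc1)OC2=O
F6 | step 9 | methyl 2-(benzyloxy)-6-bromo-5-hydroxy-4-[(4-methoxybenzyl)oxy]-3-methylbenzoate | COC(=O)c1c(Br)c(O)c(OCc2ccc(OC)cc2)c(C)c1OCc1ccccc1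
F0 | step 19 | none | none
F7 | step 2 | 4-methoxy-6-methyl-2H-pyran-2-one | COc1cc(C)oc(=O)c1
F8 | step 2 | 3-bromo-4-methoxy-6-methyl-2H-pyran-2-one | COc1cc(C)oc(=O)c1Br
A1 | alternative 1 | depside: 5-[(2,3-dihydroxy-4-methoxy-6-methylbenzoyl)oxy]-7-hydroxy-6-methylisobenzofuran-1(3H)-one | COc1cc(C)c(C(=O)Oc2cc3COC(=O)c3c(O)c2C)c(O)c1O
A2 | alternative 1 | depsidone phthalide lacking only the lactol hydroxyl | COc1cc(C)c2c(c1O)Oc1c(c(C)c(O)c3c1COC3=O)OC2=O
A3 | alternative 2 | tert-butyl 3-(benzyloxy)-2-[(1,1-dimethoxy-4-oxohex-2-en-3-yl)oxy]-4-methoxy-6-methylbenzoate | CCC(=O)C(=CC(OC)OC)Oc1c(OCc2ccccc2)c(OC)cc(C)c1C(=O)OC(C)(C)C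
A4 | alternative 2 | methyl 5-aryloxy-6-(dimethoxymethyl)-3-methyl-2,4-dioxocyclohexane-1-carboxylate (mixture of diastereomers and tautomers) | COC(=O)C1C(=O)C(C)C(=O)C(Oc2c(OCc3ccccc3)c(OC)cc(C)c2C(=O)OC(C)(C)C)C1C(OC)OC
A5 | alternative 3 | depsidone-fused 2-benzyloxybenzocyclobutenone, di-O-benzyl protected | COc1cc(C)c2c(c1OCc1ccccc1)Oc1c(c(C)c(OCc3ccccc3)c3c1[C@H](OCc1ccccc1)C3=O)OC2=O
A6 | alternative 3 | tribenzyl-protected target with the (R)-acetal carbon | COc1cc(C)c2c(c1OCc1ccccc1)Oc1c(c(C)c(OCc3ccccc3)c3c1[C@H](OCc1ccccc1)OC3=O)OC2=O
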